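**Retrosynthetic overview**

1. The target comes from its aryl TBS ether by buffered fluoride; both sensitive ketones (C5, C12) come from a 5,12-diol by one late double oxidation.
2. Key disconnection C4–C5: α-selective carbonyl allylation of an E-enal (fragment 2, C5–C16) with the allylbarium made from an E-allylic chloride (fragment 1, arene plus C1–C4).
3. Fragment 1: 4-methoxy-2-methylphenol, ortho-bromination, aryl Grignard prenylation, E-selective allylic oxidation, chloride.
4. Fragment 2: Evans methylation sets C11; allyl Grignard addition builds C12–C13, cross-metathesis gives the prenyl end, and carboalumination fixes the E C6=C7 alkene.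
5. No ring is formed; the benzene ring is bought.

Assumption: side-chain carbons are numbered C1 (benzylic CH2) to C16; the carbinol centres at C5 and C12 are carried as epimer mixtures because both end as ketones.

**Route**

Step 1
Reactants: 1 4-methoxy-2-methylphenol
Product: 2 2-bromo-4-methoxy-6-methylphenol
Conditions: NBS (1.0 equiv), i-Pr2NH (10 mol%), CH2Cl2, 0 °C
Reagents that add atoms: N-bromosuccinimide, O=C1CCC(=O)N1Br
Why: Electrophilic aromatic bromination goes ortho to the free hydroxyl, the strongest director, at the only open ortho position (para carries the methoxy group).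

Step 2
Reactants: 2 2-bromo-4-methoxy-6-methylphenol
Product: 3 (2-bromo-4-methoxy-6-methylphenoxy)(tert-butyl)dimethylsilane
Conditions: TBSCl, imidazole, DMF, rt
Reagents that add atoms: TBSCl, CC(C)(C)[Si](C)(C)Cl
Why: Standard phenol silylation gives an ether that tolerates Grignard, barium and oxidation chemistry and is removed last with fluoride.

Step 3
Reactants: 3 (2-bromo-4-methoxy-6-methylphenoxy)(tert-butyl)dimethylsilane; 4 prenyl bromide (1-bromo-3-methylbut-2-ene)
Product: 6 tert-butyl[4-methoxy-2-methyl-6-(3-methylbut-2-en-1-yl)phenoxy]dimethylsilane, via arylmagnesium bromide 5 (not isolated)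
Conditions: Mg, THF, reflux; then 4, Li2CuCl4 (3 mol%), THF, −10 °C to rt
Reagents that add atoms: Mg, [Mg] (stays only in intermediate 5)
Why: Grignard formation followed by Kochi copper-catalysed allylic substitution puts the aryl group on the unhindered CH2 end of prenyl bromide (attack at the other end would build a quaternary carbon), and an ortho-silyloxy aryl Grignard, unlike the aryllithium, does not suffer silyl migration.

Step 4
Reactants: 6 tert-butyl[4-methoxy-2-methyl-6-(3-methylbut-2-en-1-yl)phenoxy]dimethylsilane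
Product: 8 (E)-4-[2-(tert-butyldimethylsilyloxy)-5-methoxy-3-methylphenyl]-2-methylbut-2-en-1-ol, via over-oxidised enal 7 (not isolated)
Conditions: SeO2 (0.3 equiv), t-BuOOH (2.5 equiv), salicylic acid (10 mol%), CH2Cl2, rt; then NaBH4, MeOH, 0 °C
Reagents that add atoms: tert-butyl hydroperoxide, CC(C)(C)OO (its oxygen is passed on by SeO2, O=[Se]=O)
Why: Sharpless SeO2/t-BuOOH allylic oxidation (ene reaction then [2,3]-sigmatropic shift) attacks the E-methyl of the gem-dimethyl terminus with high E selectivity, and the borohydride finish returns the over-oxidised enal 7 to the alcohol.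

Step 5
Reactants: 8 (E)-4-[2-(tert-butyldimethylsilyloxy)-5-methoxy-3-methylphenyl]-2-methylbut-2-en-1-ol
Product: 10 tert-butyl{2-[(E)-4-chloro-3-methylbut-2-en-1-yl]-4-methoxy-6-methylphenoxy}dimethylsilane (fragment 1), via allylic mesylate 9 (not isolated)
Conditions: MsCl, 2,4,6-collidine, LiCl, DMF, 0 °C
Reagents that add atoms: LiCl, [Li+].[Cl-]; MsCl, CS(=O)(=O)Cl (its mesyl group stays only in intermediate 9)
Why: Collington–Meyers chlorination (mesylation then SN2 displacement by chloride) converts a primary allylic alcohol to the chloride without allylic transposition or E/Z scrambling.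

Step 6
Reactants: 11 hept-6-ynoic acid; 12 (R)-4-benzyl-2-oxazolidinone
Product: 14 (R)-4-benzyl-3-(hept-6-ynoyl)oxazolidin-2-one, via mixed pivalic anhydride 13 (not isolated)
Conditions: t-BuCOCl, Et3N, THF, −20 °C; then 12, LiCl, −20 °C to rt
Reagents that add atoms: pivaloyl chloride, CC(C)(C)C(=O)Cl (its acyl group stays only in intermediate 13)
Why: N-acylation of the Evans oxazolidinone through the mixed anhydride (LiCl/Et3N variant) is a standard high-yielding imide formation.

Step 7
Reactants: 14 (R)-4-benzyl-3-(hept-6-ynoyl)oxazolidin-2-one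
Product: 16 (R)-4-benzyl-3-[(R)-2-methylhept-6-ynoyl]oxazolidin-2-one, via sodium Z-enolate 15 (not isolated)
Conditions: NaN(SiMe3)2 (1.1 equiv), THF, −78 °C; MeI, −78 to −40 °C; chromatography
Reagents that add atoms: MeI, CI; NaN(SiMe3)2, [Na+].C[Si](C)(C)[N-][Si](C)(C)C (sodium stays only in intermediate 15)
Why: Evans asymmetric alkylation: the chelated Z-enolate is methylated on the face away from the benzyl group, which with the (R)-auxiliary sets C11 as R (dr about 95:5, minor isomer removed), the imide α-proton being far more acidic than the alkyne proton.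

Step 8
Reactants: 16 (R)-4-benzyl-3-[(R)-2-methylhept-6-ynoyl]oxazolidin-2-one
Product: 17 (R)-2-methylhept-6-yn-1-ol
Conditions: LiBH4, MeOH (1 equiv), Et2O, 0 °C
Reagents that add atoms: none
Why: Reductive cleavage of the N-acyl oxazolidinone with LiBH4 releases the primary alcohol without touching the stereocentre or the alkyne, and the auxiliary is recovered.

Step 9
Reactants: 17 (R)-2-methylhept-6-yn-1-ol
Product: 18 (R)-2-methylhept-6-ynal
Conditions: Dess–Martin periodinane, NaHCO3, CH2Cl2, 0 °C to rt; used at once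
Reagents that add atoms: none
Why: Buffered Dess–Martin oxidation gives the α-branched aldehyde under non-epimerising conditions.

Step 10
Reactants: 18 (R)-2-methylhept-6-ynal; 19 allylmagnesium bromide
Product: 20 (4RS,5R)-5-methyldec-1-en-9-yn-4-ol
Conditions: Et2O, −78 °C; aq. NH4Cl
Reagents that add atoms: none
Why: Grignard carbonyl allylation at −78 °C outruns enolisation and alkyne deprotonation; the new C12 carbinol forms as an epimer mixture, which does not matter because it is oxidised in step 17.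

Step 11
Reactants: 20 (4RS,5R)-5-methyldec-1-en-9-yn-4-ol
Product: 21 triethyl{[(4RS,5R)-5-methyldec-1-en-9-yn-4-yl]oxy}silane
Conditions: TESCl, imidazole, CH2Cl2, 0 °C to rt
Reagents that add atoms: TESCl, CC[Si](CC)(CC)Cl
Why: Silylation; a TES ether survives the aluminium, ruthenium and barium reagents ahead but can later be removed with mild acid beside the aryl TBS ether.

Step 12
Reactants: 21 triethyl{[(4RS,5R)-5-methyldec-1-en-9-yn-4-yl]oxy}silane
Product: 24 (2E,7R,8RS)-3,7-dimethyl-8-(triethylsilyloxy)undeca-2,10-dien-1-ol, via alkenyldimethylalane 22 (not isolated), via lithium alkenylalanate 23 (not isolated)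
Conditions: Me3Al (2.5 equiv), Cp2ZrCl2 (0.25 equiv), CH2Cl2, 0 °C to rt; evaporate; n-BuLi, THF, −78 to 0 °C; (CH2O)n, rt; aq. potassium sodium tartrate
Reagents that add atoms: Me3Al, C[Al](C)C; paraformaldehyde, as formaldehyde C=O; n-BuLi, CCCC[Li] (butyl and lithium stay only in intermediate 23)
Why: Negishi zirconium-catalysed carboalumination adds methyl and aluminium syn across the terminal alkyne (methyl to the internal carbon), which fixes the E-trisubstituted alkene; the monosubstituted alkene reacts far more slowly, and the alanate is hydroxymethylated with retention.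

Step 13
Reactants: 24 (2E,7R,8RS)-3,7-dimethyl-8-(triethylsilyloxy)undeca-2,10-dien-1-ol; 25 2-methylbut-2-ene
Product: 26 (2E,7R,8RS)-3,7,11-trimethyl-8-(triethylsilyloxy)dodeca-2,10-dien-1-ol
Conditions: second-generation Grubbs catalyst RuCl2(=CHPh)(PCy3)(H2IMes) (3 mol%), 25 (large excess)/CH2Cl2, rt, sealed vessel
Reagents that add atoms: none
Why: Olefin cross-metathesis with 2-methylbut-2-ene turns the terminal vinyl group into the prenyl terminus, the trisubstituted allylic-alcohol alkene being inert to the catalyst.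

Step 14
Reactants: 26 (2E,7R,8RS)-3,7,11-trimethyl-8-(triethylsilyloxy)dodeca-2,10-dien-1-ol
Product: 27 (2E,7R,8RS)-3,7,11-trimethyl-8-(triethylsilyloxy)dodeca-2,10-dienal (fragment 2)
Conditions: MnO2 (20 equiv), CH2Cl2, rt
Reagents that add atoms: none
Why: MnO2 oxidises only the allylic alcohol and gives the E-enal without isomerisation.

Step 15
Reactants: 10 tert-butyl{2-[(E)-4-chloro-3-methylbut-2-en-1-yl]-4-methoxy-6-methylphenoxy}dimethylsilane; 27 (2E,7R,8RS)-3,7,11-trimethyl-8-(triethylsilyloxy)dodeca-2,10-dienal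
Product: 29 (2E,6E,5RS,11R,12RS)-1-[2-(tert-butyldimethylsilyloxy)-5-methoxy-3-methylphenyl]-3,7,11,15-tetramethyl-12-(triethylsilyloxy)hexadeca-2,6,14-trien-5-ol, via allylbarium chloride 28 (not isolated)
Conditions: BaI2 (anhydrous), Li, biphenyl, THF, rt; 10 (1.6 equiv), −78 °C; 27 (1.0 equiv), −78 °C; aq. NH4Cl
Reagents that add atoms: BaI2, [Ba+2].[I-].[I-] (barium stays only in intermediate 28)
Why: Yamamoto allylbarium carbonyl allylation: the allylbarium formed at −78 °C keeps its E geometry and attacks the aldehyde carbonyl (1,2) through its unsubstituted α-carbon, which forges C4–C5 and joins the two fragments.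

Step 16
Reactants: 29 (2E,6E,5RS,11R,12RS)-1-[2-(tert-butyldimethylsilyloxy)-5-methoxy-3-methylphenyl]-3,7,11,15-tetramethyl-12-(triethylsilyloxy)hexadeca-2,6,14-trien-5-ol
Product: 30 (2E,6E,5RS,11R,12RS)-1-[2-(tert-butyldimethylsilyloxy)-5-methoxy-3-methylphenyl]-3,7,11,15-tetramethylhexadeca-2,6,14-triene-5,12-diol
Conditions: PPTS (0.2 equiv), MeOH/CH2Cl2, 0 °C to rt
Reagents that add atoms: none
Why: Acid-catalysed methanolysis cleaves the secondary alkyl TES ether, while the hindered aryl TBS ether, far more stable to acid, stays and the conditions are too mild to ionise the allylic C5 alcohol.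

Step 17
Reactants: 30 (2E,6E,5RS,11R,12RS)-1-[2-(tert-butyldimethylsilyloxy)-5-methoxy-3-methylphenyl]-3,7,11,15-tetramethylhexadeca-2,6,14-triene-5,12-diol
Product: 31 (2E,6E,11R)-1-[2-(tert-butyldimethylsilyloxy)-5-methoxy-3-methylphenyl]-3,7,11,15-tetramethylhexadeca-2,6,14-triene-5,12-dione
Conditions: Dess–Martin periodinane (3 equiv), NaHCO3, CH2Cl2, 0 °C to rt
Reagents that add atoms: none
Why: Bicarbonate-buffered Dess–Martin oxidation converts both secondary alcohols to ketones, merging all epimers, without moving the β,γ-double bonds into conjugation or epimerising C11.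

Step 18
Reactants: 31 (2E,6E,11R)-1-[2-(tert-butyldimethylsilyloxy)-5-methoxy-3-methylphenyl]-3,7,11,15-tetramethylhexadeca-2,6,14-triene-5,12-dione
Product: 32 (2E,6E,11R)-1-(2-hydroxy-5-methoxy-3-methylphenyl)-3,7,11,15-tetramethylhexadeca-2,6,14-triene-5,12-dione (CNP0301021.2)
Conditions: Bu4NF/AcOH (1:1), THF, 0 °C
Reagents that add atoms: none
Why: Fluoride desilylation of the aryl silyl ether buffered with acetic acid is close to neutral, so the skipped enone, the β,γ-unsaturated ketone and the α-stereocentre survive.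

**Compound list**

1 | 4-methoxy-2-methylphenol | COc1ccc(O)c(C)c1 | starting material
2 | 2-bromo-4-methoxy-6-methylphenol | COc1cc(C)c(O)c(Br)c1 | intermediate
3 | (2-bromo-4-methoxy-6-methylphenoxy)(tert-butyl)dimethylsilane | COc1cc(C)c(O[Si](C)(C)C(C)(C)C)c(Br)c1 | intermediate
4 | prenyl bromide (1-bromo-3-methylbut-2-ene) | CC(C)=CCBr | starting material
5 | [2-(tert-butyldimethylsilyloxy)-5-methoxy-3-methylphenyl]magnesium bromide | COc1cc(C)c(O[Si](C)(C)C(C)(C)C)c([Mg]Br)c1 | intermediate (not isolated)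
6 | tert-butyl[4-methoxy-2-methyl-6-(3-methylbut-2-en-1-yl)phenoxy]dimethylsilane | COc1cc(C)c(O[Si](C)(C)C(C)(C)C)c(CC=C(C)C)c1 | intermediate
7 | (E)-4-[2-(tert-butyldimethylsilyloxy)-5-methoxy-3-methylphenyl]-2-methylbut-2-enal | COc1cc(C)c(O[Si](C)(C)C(C)(C)C)c(C/C=C(\C)C=O)c1 | intermediate (not isolated)
8 | (E)-4-[2-(tert-butyldimethylsilyloxy)-5-methoxy-3-methylphenyl]-2-methylbut-2-en-1-ol | COc1cc(C)c(O[Si](C)(C)C(C)(C)C)c(C/C=C(\C)CO)c1 | intermediate
9 | (E)-4-[2-(tert-butyldimethylsilyloxy)-5-methoxy-3-methylphenyl]-2-methylbut-2-en-1-yl methanesulfonate | COc1cc(C)c(O[Si](C)(C)C(C)(C)C)c(C/C=C(\C)COS(C)(=O)=O)c1 | intermediate (not isolated)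
10 | tert-butyl{2-[(E)-4-chloro-3-methylbut-2-en-1-yl]-4-methoxy-6-methylphenoxy}dimethylsilane | COc1cc(C)c(O[Si](C)(C)C(C)(C)C)c(C/C=C(\C)CCl)c1 | intermediate
11 | hept-6-ynoic acid | C#CCCCCC(=O)O | starting material
12 | (R)-4-benzyl-2-oxazolidinone | O=C1N[C@H](Cc2ccccc2)CO1 | starting material
13 | hept-6-ynoic pivalic anhydride | C#CCCCCC(=O)OC(=O)C(C)(C)C | intermediate (not isolated)
14 | (R)-4-benzyl-3-(hept-6-ynoyl)oxazolidin-2-one | C#CCCCCC(=O)N1[C@H](Cc2ccccc2)COC1=O | intermediate
15 | sodium (Z)-enolate of 14 | C#CCCC/C=C(\O[Na])N1[C@H](Cc2ccccc2)COC1=O | intermediate (not isolated)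
16 | (R)-4-benzyl-3-[(R)-2-methylhept-6-ynoyl]oxazolidin-2-one | C#CCCC[C@@H](C)C(=O)N1[C@H](Cc2ccccc2)COC1=O | intermediate
17 | (R)-2-methylhept-6-yn-1-ol | C#CCCC[C@@H](C)CO | intermediate
18 | (R)-2-methylhept-6-ynal | C#CCCC[C@@H](C)C=O | intermediate
19 | allylmagnesium bromide | C=CC[Mg]Br | starting material
20 | (4RS,5R)-5-methyldec-1-en-9-yn-4-ol | C#CCCC[C@@H](C)C(O)CC=C | intermediate
21 | triethyl{[(4RS,5R)-5-methyldec-1-en-9-yn-4-yl]oxy}silane | C#CCCC[C@@H](C)C(O[Si](CC)(CC)CC)CC=C | intermediate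
22 | dimethyl[(1E,6R,7RS)-2,6-dimethyl-7-(triethylsilyloxy)deca-1,9-dien-1-yl]alane | C[Al](C)/C=C(\C)CCC[C@@H](C)C(O[Si](CC)(CC)CC)CC=C | intermediate (not isolated)
23 | lithium butyl(dimethyl)[(1E,6R,7RS)-2,6-dimethyl-7-(triethylsilyloxy)deca-1,9-dien-1-yl]alanate | [Li+].CCCC[Al-](C)(C)/C=C(\C)CCC[C@@H](C)C(O[Si](CC)(CC)CC)CC=C | intermediate (not isolated)
24 | (2E,7R,8RS)-3,7-dimethyl-8-(triethylsilyloxy)undeca-2,10-dien-1-ol | OC/C=C(\C)CCC[C@@H](C)C(O[Si](CC)(CC)CC)CC=C | intermediate
25 | 2-methylbut-2-ene | CC=C(C)C | starting material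
26 | (2E,7R,8RS)-3,7,11-trimethyl-8-(triethylsilyloxy)dodeca-2,10-dien-1-ol | OC/C=C(\C)CCC[C@@H](C)C(O[Si](CC)(CC)CC)CC=C(C)C | intermediate
27 | (2E,7R,8RS)-3,7,11-trimethyl-8-(triethylsilyloxy)dodeca-2,10-dienal | O=C/C=C(\C)CCC[C@@H](C)C(O[Si](CC)(CC)CC)CC=C(C)C | intermediate
28 | {(E)-4-[2-(tert-butyldimethylsilyloxy)-5-methoxy-3-methylphenyl]-2-methylbut-2-en-1-yl}barium chloride | COc1cc(C)c(O[Si](C)(C)C(C)(C)C)c(C/C=C(\C)C[Ba]Cl)c1 | intermediate (not isolated)
29 | (2E,6E,5RS,11R,12RS)-1-[2-(tert-butyldimethylsilyloxy)-5-methoxy-3-methylphenyl]-3,7,11,15-tetramethyl-12-(triethylsilyloxy)hexadeca-2,6,14-trien-5-ol | COc1cc(C)c(O[Si](C)(C)C(C)(C)C)c(C/C=C(\C)CC(O)/C=C(\C)CCC[C@@H](C)C(O[Si](CC)(CC)CC)CC=C(C)C)c1 | intermediate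
30 | (2E,6E,5RS,11R,12RS)-1-[2-(tert-butyldimethylsilyloxy)-5-methoxy-3-methylphenyl]-3,7,11,15-tetramethylhexadeca-2,6,14-triene-5,12-diol | COc1cc(C)c(O[Si](C)(C)C(C)(C)C)c(C/C=C(\C)CC(O)/C=C(\C)CCC[C@@H](C)C(O)CC=C(C)C)c1 | intermediate
31 | (2E,6E,11R)-1-[2-(tert-butyldimethylsilyloxy)-5-methoxy-3-methylphenyl]-3,7,11,15-tetramethylhexadeca-2,6,14-triene-5,12-dione | COc1cc(C)c(O[Si](C)(C)C(C)(C)C)c(C/C=C(\C)CC(=O)/C=C(\C)CCC[C@@H](C)C(=O)CC=C(C)C)c1 | intermediate
32 | (2E,6E,11R)-1-(2-hydroxy-5-methoxy-3-methylphenyl)-3,7,11,15-tetramethylhexadeca-2,6,14-triene-5,12-dione | COc1cc(C)c(O)c(C/C=C(\C)CC(=O)/C=C(\C)CCC[C@@H](C)C(=O)CC=C(C)C)c1 | target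

**Count**

Total steps: 18 (5 to fragment 1, 9 to fragment 2, 4 from the union to the target). Longest linear sequence: 13 steps (steps 6 to 18).

**Three steps most likely to fail, each with a fallback**

Step 15 (allylbarium union). The risks are γ-attack, loss of E geometry on warming, or poor formation of the barium reagent. The fallback sets out from 10 and 27 and comes back at 31. Chloride 10 is treated with PhSO2Na in DMF to give tert-butyl{4-methoxy-2-methyl-6-[(E)-3-methyl-4-(phenylsulfonyl)but-2-en-1-yl]phenoxy}dimethylsilane F1. Deprotonation with n-BuLi in THF at −78 °C gives the α-lithio sulfone F2 (not isolated), which adds through its sulfonyl-bearing carbon to the carbonyl of enal 27 to give the β-hydroxy sulfone F3. Buffered Dess–Martin oxidation gives the β-keto sulfone F4. SmI2 in THF/MeOH at −78 °C removes the sulfonyl group and leaves the C5 ketone 12-TES ether F5. PPTS in MeOH frees the 12-hydroxy 5-ketone F6, and Dess–Martin oxidation then gives diketone 31.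

Step 4 (SeO2 allylic oxidation). The risks are a modest yield, over-oxidation and attack on the electron-rich arene. The fallback sets out from 6 and comes back at 8. Alkene 6 is cleaved with OsO4 (cat.), NaIO4 and 2,6-lutidine in dioxane/water, through the vicinal diol F7 (not isolated), to the arylacetaldehyde F8. Wittig reaction with ethyl 2-(triphenylphosphoranylidene)propanoate in CH2Cl2 gives the ethyl (E)-enoate F9 with high E selectivity. Reduction with i-Bu2AlH in CH2Cl2 at −78 °C gives allylic alcohol 8.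

Step 12 (carboalumination beside a terminal alkene, then hydroxymethylation). The risks are competing reaction at the monosubstituted alkene and incomplete trapping. The fallback sets out from 18 and comes back at 26, and it makes step 13 unnecessary. Aldehyde 18 is treated at −78 °C with prenylbarium chloride F10 (from 1-chloro-3-methylbut-2-ene and barium made from BaI2 and lithium biphenylide), which adds through its unsubstituted carbon to give the prenyl carbinol (5RS,6R)-2,6-dimethylundec-2-en-10-yn-5-ol F11. TESCl and imidazole give its triethylsilyl ether F12. The Me3Al/Cp2ZrCl2 carboalumination is then run on this substrate, whose only alkene is trisubstituted and inert; it gives the alkenyldimethylalane F13 and, after n-BuLi, the lithium alanate F14 (neither isolated), and paraformaldehyde then gives 26 directly.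

**Further compounds**

F1 | step 15 | tert-butyl{4-methoxy-2-methyl-6-[(E)-3-methyl-4-(phenylsulfonyl)but-2-en-1-yl]phenoxy}dimethylsilane | COc1cc(C)c(O[Si](C)(C)C(C)(C)C)c(C/C=C(\C)CS(=O)(=O)c2ccccc2)c1
F2 | step 15 | α-lithio derivative of sulfone F1 | COc1cc(C)c(O[Si](C)(C)C(C)(C)C)c(C/C=C(\C)C([Li])S(=O)(=O)c2ccccc2)c1
F3 | step 15 | β-hydroxy sulfone (29 carrying a phenylsulfonyl group at C4) | COc1cc(C)c(O[Si](C)(C)C(C)(C)C)c(C/C=C(\C)C(C(O)/C=C(\C)CCC[C@@H](C)C(O[Si](CC)(CC)CC)CC=C(C)C)S(=O)(=O)c2ccccc2)c1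
F4 | step 15 | β-keto sulfone (C5 ketone, phenylsulfonyl at C4, 12-TES ether) | COc1cc(C)c(O[Si](C)(C)C(C)(C)C)c(C/C=C(\C)C(C(=O)/C=C(\C)CCC[C@@H](C)C(O[Si](CC)(CC)CC)CC=C(C)C)S(=O)(=O)c2ccccc2)c1
F5 | step 15 | (2E,6E,11R,12RS)-1-[2-(tert-butyldimethylsilyloxy)-5-methoxy-3-methylphenyl]-3,7,11,15-tetramethyl-12-(triethylsilyloxy)hexadeca-2,6,14-trien-5-one | COc1cc(C)c(O[Si](C)(C)C(C)(C)C)c(C/C=C(\C)CC(=O)/C=C(\C)CCC[C@@H](C)C(O[Si](CC)(CC)CC)CC=C(C)C)c1
F6 | step 15 | (2E,6E,11R,12RS)-1-[2-(tert-butyldimethylsilyloxy)-5-methoxy-3-methylphenyl]-12-hydroxy-3,7,11,15-tetramethylhexadeca-2,6,14-trien-5-one | COc1cc(C)c(O[Si](C)(C)C(C)(C)C)c(C/C=C(\C)CC(=O)/C=C(\C)CCC[C@@H](C)C(O)CC=C(C)C)c1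
F7 | step 4 | 4-[2-(tert-butyldimethylsilyloxy)-5-methoxy-3-methylphenyl]-2-methylbutane-2,3-diol | COc1cc(C)c(O[Si](C)(C)C(C)(C)C)c(CC(O)C(C)(C)O)c1
F8 | step 4 | [2-(tert-butyldimethylsilyloxy)-5-methoxy-3-methylphenyl]acetaldehyde | COc1cc(C)c(O[Si](C)(C)C(C)(C)C)c(CC=O)c1
F9 | step 4 | ethyl (E)-4-[2-(tert-butyldimethylsilyloxy)-5-methoxy-3-methylphenyl]-2-methylbut-2-enoate | COc1cc(C)c(O[Si](C)(C)C(C)(C)C)c(C/C=C(\C)C(=O)OCC)c1
F10 | step 12 | prenylbarium chloride | CC(C)=CC[Ba]Cl
F11 | step 12 | (5RS,6R)-2,6-dimethylundec-2-en-10-yn-5-ol | C#CCCC[C@@H](C)C(O)CC=C(C)C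
F12 | step 12 | triethylsilyl ether of F11 | C#CCCC[C@@H](C)C(O[Si](CC)(CC)CC)CC=C(C)C
F13 | step 12 | dimethyl[(1E,6R,7RS)-2,6,10-trimethyl-7-(triethylsilyloxy)undeca-1,9-dien-1-yl]alane | C[Al](C)/C=C(\C)CCC[C@@H](C)C(O[Si](CC)(CC)CC)CC=C(C)C
F14 | step 12 | lithium butyl(dimethyl)[(1E,6R,7RS)-2,6,10-trimethyl-7-(triethylsilyloxy)undeca-1,9-dien-1-yl]alanate | [Li+].CCCC[Al-](C)(C)/C=C(\C)CCC[C@@H](C)C(O[Si](CC)(CC)CC)CC=C(C)C
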